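The rate constants were drawn at random within sensible limits; the run is a simulation.

Slowness was where I started: with the electrophile as charged in Monday's flask, the nucleophile needed 1.0 min to halve by coupling alone, and free target needed less, 0.56 min, to halve by its side step alone.

common to all: electrophile 1.6 M; free base 1.92 M; protonated nucleophile 1.44 M

| run | time |
|---|---|
| Monday's | 1.0 min |
| Friday's | 2.5 min |

    electrophile + nucleophile → acid set free + target (k1 = 0.0072 M⁻¹ s⁻¹)
    nucleophile + acid set free ⇌ protonated nucleophile, settled at all times (K2 = 54 M⁻¹)
    acid set free + free base ⇌ salt of the base, settled at all times (K3 = 3800 M⁻¹)
    electrophile + target → side product (k4 = 0.013 M⁻¹ s⁻¹)
    free base + target ⇌ idle adduct, settled at all times (K5 = 3.3 M⁻¹)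

- percentages count the electrophile that a species holds: one side product counts as two
- target is meant together with its idle adduct
- run time (Monday's): 1.0 min

1. which of these there is most of at the end, counted by the electrophile in it, Monday's (side product / electrophile / target)
2. which of these there is most of at the end, counted by the electrophile in it, Friday's (side product / electrophile / target)
3. final amount of the leader among these, as a percentage of the electrophile charged, in Monday's
4. final amount of the leader among these, as a percentage of the electrophile charged, in Friday's

- Free target gains by coupling and loses by the side step, and both rates carry c(electrophile), so that factor cancels. I named the rate constant of coupling over that of the side step the ceiling ratio, 0.554 (the selectivity factor). Free target stops rising when c(free target) equals this ratio times c(nucleophile).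
- At that ceiling the side step removes electrophile as fast as coupling does, so electrophile leaves twice as fast as by coupling. Before the ceiling it leaves more slowly, so I took the midway rate, a pseudo-first-order decay with one and a half times the coupling constant times c(nucleophile).
- The free base binds acid more strongly than the nucleophile does, so it frees the nucleophile and has 0.480 M to spare for acid set free. Beyond that, acid also takes nucleophile. I therefore guessed a mean c(nucleophile) of 1.01 M over Monday's flask and 0.720 M over Friday's; these are guesses, not derivations.
- I put target at the ceiling on that mean and gave side product the remainder. For Monday's flask this made electrophile the leader, at 52.0%. For Friday's flask it made side product the leader, at 43.9%.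
- The forecast named electrophile at 57% for Monday's flask and side product at 50% for Friday's, on the ground of the “target's continued reaction with electrophile”.
- Monday's flask gave electrophile in the lead at 57.0%, and Friday's gave side product at 49.8%, with electrophile at 28.2% and target at 22.0%. With these charges, electrophile and side product stood level at 1.80 min.
- In Friday's flask, the 0.371 M of nucleophile at the end set a ceiling of 0.206 M. Free target stood above it at 0.320 M, and target with its adduct had gone from 24.3% at 1.25 min to 22.0%. The neighbour of Friday's charged with 0.96 M of electrophile, its other charges and time unchanged, ended with 0.667 M of nucleophile, a ceiling of 0.370 M. Its free target stood below that at 0.307 M, and target led there with 40.0% of its charge against 35.1% in side product.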